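**Strategy**

Numbering: tetrahydrofuran O1, C2 (ring B), spiro C3 (epoxide C6, O7), C4 (benzyl carbon C8 of ring A), C5. Everything rests on disconnecting C2–C3 together with a temporary O1–C6 bond: the key step exploits the vicinal oxygenated carbons C2 and C3, which a Paternò–Büchi [2+2] photocycloaddition of the ring B aldehyde across the C3=C6 bond of a silyl enol ether sets in one operation as an oxetane. The precursor is the kinetic trimethylsilyl enol ether of an (S)-methyl ketone whose C4 carries the ring A benzyl arm and a bulky trityloxymethyl arm (C5). Afterwards O1 is moved from C6 to C5 and O7 closes the epoxide.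

Key step: step 9

**Remarks on the chemistry**

- The atom labels above are used for all intermediates. In the target C2, C3 and C4 are all (S); ring B, C6 and the ring A benzyl group lie on one face of the tetrahydrofuran and O7 on the other.
- The auxiliary has to be (R)-4-benzyl-2-oxazolidinone. On the chelated Z-enolate the electrophile enters anti to the auxiliary benzyl group, which gives (S) at C4 only from the (R)-auxiliary; the (S)-auxiliary would lead into the enantiomeric series.
- Protecting groups are chosen for the endgame: C5–OH as trityl ether (bulky, acid-labile, fluoride- and base-stable), ring A phenol as triisopropylsilyl ether (acid-stable), ring B phenol as pivalate, O7 as trimethylsilyl ether. C5 can then be unmasked by acid without exposing a phenol.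
- The C5 leaving group is made only after the oxetane has been opened, because a C5 sulfonate would be displaced by selenolate faster than the oxetane reacts.
- Assumption: the acid, vanillin and the auxiliary are purchased.
- Abbreviations: TIPS = triisopropylsilyl, Tr = trityl, Piv = pivaloyl, TMS = trimethylsilyl, Ts = 4-toluenesulfonyl.

**Route**

Step 1
Reactants: 1 3-(3-hydroxy-4-methoxyphenyl)propanoic acid
Product: 3 3-[4-methoxy-3-(triisopropylsilyloxy)phenyl]propanoic acid, via silyl ester 2 (not isolated)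
Conditions: i-Pr3SiCl (2.2 equiv), imidazole, DMF, rt; then K2CO3, MeOH/H2O, rt; 1 M HCl
Reagents that add atoms: chlorotriisopropylsilane, CC(C)[Si](Cl)(C(C)C)C(C)C
Why: Imidazole-promoted silylation caps phenol and acid, and mild carbonate hydrolysis then frees only the labile silyl ester, leaving an aryl silyl ether that should survive the Lewis acid, organometallic, amide-base, selenolate and acid steps ahead (silyl ether protection).

Step 2
Reactants: 3 3-[4-methoxy-3-(triisopropylsilyloxy)phenyl]propanoic acid; 4 (R)-4-benzyl-2-oxazolidinone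
Product: 6 (R)-4-benzyl-3-{3-[4-methoxy-3-(triisopropylsilyloxy)phenyl]propanoyl}oxazolidin-2-one, via mixed anhydride 5 (not isolated)
Conditions: t-BuCOCl, Et3N, THF, −20 °C; then LiCl, 4, −20 °C → rt
Reagents that add atoms: none
Why: N-Acylation of the oxazolidinone through the mixed pivalic anhydride with LiCl/Et3N activation is a standard one-pot imide synthesis that attacks the less hindered anhydride carbonyl and needs no strong base.

Step 3
Reactants: 6 (R)-4-benzyl-3-{3-[4-methoxy-3-(triisopropylsilyloxy)phenyl]propanoyl}oxazolidin-2-one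
Product: 7 (R)-4-benzyl-3-{(S)-3-hydroxy-2-[4-methoxy-3-(triisopropylsilyloxy)benzyl]propanoyl}oxazolidin-2-one
Conditions: TiCl4, i-Pr2NEt, CH2Cl2, 0 °C; then 1,3,5-trioxane, TiCl4, 0 °C
Reagents that add atoms: 1,3,5-trioxane (one CH2O unit), C1OCOCO1
Why: Evans titanium-enolate hydroxymethylation: the chelated Z-enolate is attacked by TiCl4-activated formaldehyde on the face away from the auxiliary benzyl group, which with the (R)-auxiliary sets C4 as (S); the aryl silyl ether tolerates TiCl4 at 0 °C.

Step 4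
Reactants: 7 (R)-4-benzyl-3-{(S)-3-hydroxy-2-[4-methoxy-3-(triisopropylsilyloxy)benzyl]propanoyl}oxazolidin-2-one
Product: 8 (S)-3-hydroxy-N-methoxy-2-[4-methoxy-3-(triisopropylsilyloxy)benzyl]-N-methylpropanamide
Conditions: MeNH(OMe)·HCl, AlMe3, CH2Cl2, −20 → 0 °C; aq. Rochelle salt
Reagents that add atoms: N,O-dimethylhydroxylamine hydrochloride, CNOC.Cl
Why: Weinreb transamination of the imide with the chloroaluminium amide is directed to the exocyclic carbonyl by the aluminium alkoxide of the free C5 hydroxyl, releases the auxiliary for reuse and leaves C4 untouched.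

Step 5
Reactants: 8 (S)-3-hydroxy-N-methoxy-2-[4-methoxy-3-(triisopropylsilyloxy)benzyl]-N-methylpropanamide
Product: 9 (S)-N-methoxy-2-[4-methoxy-3-(triisopropylsilyloxy)benzyl]-N-methyl-3-(trityloxy)propanamide
Conditions: Ph3CCl, Et3N, 4-(dimethylamino)pyridine (cat.), CH2Cl2, rt
Reagents that add atoms: trityl chloride, ClC(c1ccccc1)(c1ccccc1)c1ccccc1
Why: Tritylation of the primary alcohol (etherification through the trityl cation) installs a group that is bulky, transparent above 300 nm, stable to Grignard reagent, amide base and selenolate, and removable by acid without touching aryl silyl ether or pivalate.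

Step 6
Reactants: 9 (S)-N-methoxy-2-[4-methoxy-3-(triisopropylsilyloxy)benzyl]-N-methyl-3-(trityloxy)propanamide
Product: 10 (S)-3-[4-methoxy-3-(triisopropylsilyloxy)benzyl]-4-(trityloxy)butan-2-one
Conditions: MeMgBr, THF, 0 °C; aq. NH4Cl
Reagents that add atoms: methylmagnesium bromide, C[Mg]Br
Why: Weinreb ketone synthesis: the magnesium-chelated tetrahedral adduct does not collapse until the quench, so one methyl group (C6) is added and the adjacent C4 centre is not enolised.

Step 7
Reactants: 10 (S)-3-[4-methoxy-3-(triisopropylsilyloxy)benzyl]-4-(trityloxy)butan-2-one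
Product: 11 (S)-3-[4-methoxy-3-(triisopropylsilyloxy)benzyl]-2-(trimethylsilyloxy)-4-(trityloxy)but-1-ene (C6H2=C3(OTMS)–C4H(C5H2OTr)(C8H2-ring A))
Conditions: LiN(i-Pr)2, Me3SiCl, THF, −78 °C (ketone added to the base/silyl chloride mixture); cold aq. NaHCO3, used crude
Reagents that add atoms: chlorotrimethylsilane, C[Si](C)(C)Cl
Why: Kinetic enolisation with in situ silyl trapping removes a proton from the unhindered methyl group (C6) rather than the branched C4–H, so the terminal silyl enol ether should form with C4 intact; it is used crude because it is hydrolytically labile.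

Step 8
Reactants: 12 vanillin (4-hydroxy-3-methoxybenzaldehyde)
Product: 13 4-formyl-2-methoxyphenyl pivalate
Conditions: t-BuCOCl, Et3N, 4-(dimethylamino)pyridine (cat.), CH2Cl2, 0 °C → rt
Reagents that add atoms: pivaloyl chloride, CC(C)(C)C(Cl)=O
Why: Base-mediated O-acylation of the phenol with an acid chloride; the ester reduces electron donation into the ring so that the lowest aldehyde triplet stays n,π* and reactive.

Step 9
Reactants: 11 (S)-3-[4-methoxy-3-(triisopropylsilyloxy)benzyl]-2-(trimethylsilyloxy)-4-(trityloxy)but-1-ene; 13 4-formyl-2-methoxyphenyl pivalate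
Product: 14 (2S,3S)-2-[3-methoxy-4-(pivaloyloxy)phenyl]-3-{(S)-1-[4-methoxy-3-(triisopropylsilyloxy)phenyl]-3-(trityloxy)propan-2-yl}-3-(trimethylsilyloxy)oxetane (ring O1–C2–C3–C6; ring B on C2 cis to the silyloxy group on C3)
Conditions: hν (300 nm, Pyrex), 13 (2 equiv), degassed PhH, 25 °C
Reagents that add atoms: none
Why: Excitation of 13 and intersystem crossing give the n,π* triplet, whose oxygen adds to the terminal carbon C6 of the enol ether to form a triplet 1,4-biradical (benzylic radical at C2, silyloxy-stabilised radical at C3) that collapses by C2–C3 recombination after spin inversion; the closest known reaction type is the Paternò–Büchi cycloaddition of aromatic aldehydes with trimethylsilyl enol ethers of methyl ketones to 3-silyloxyoxetanes. The one new ring, the oxetane, closes stepwise: O1–C6 first, then four-membered closure through C2–C3. C3 is controlled by the C4 stereocentre: with the C4 hydrogen turned into the fork between C6 and the approaching C2, the large trityloxymethyl arm lies anti to the forming bond and C2 bonds on the face flanked by the slimmer benzyl arm. C2 is controlled relative to C3 in the biradical, where ring B turns away from the branched C4 chain and should end up cis to the silyloxy group. The step needs regioselectivity (oxygen to C6, secured by the more stable silyloxy-substituted radical at C3), chemoselectivity (only the aldehyde absorbs at 300 nm) and these two diastereoselectivities, of which the facial one rests only on the size difference of the two C4 arms.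

Step 10
Reactants: 14 (2S,3S)-2-[3-methoxy-4-(pivaloyloxy)phenyl]-3-{(S)-1-[4-methoxy-3-(triisopropylsilyloxy)phenyl]-3-(trityloxy)propan-2-yl}-3-(trimethylsilyloxy)oxetane
Product: 16 (1S,2R,3S)-1-[3-methoxy-4-(pivaloyloxy)phenyl]-3-[4-methoxy-3-(triisopropylsilyloxy)benzyl]-2-[(phenylselanyl)methyl]butane-1,2,4-triol (O1–H on C2, O7–H on C3, C5–OH, C6–SePh), via hydroxy selenide 15 (not isolated)
Conditions: PhSeH (3 equiv), NaH (0.5 equiv), DMF, 80 °C; aq. work-up; then camphorsulfonic acid (cat.), MeOH/CH2Cl2, rt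
Reagents that add atoms: benzeneselenol, [SeH]c1ccccc1
Why: SN2 ring opening of the strained oxetane by the soft, weakly basic selenolate should occur at C6, the only ring carbon open to backside attack, freeing O1 on C2 with retention while the selenol buffer protonates the alkoxide at once; acid-catalysed methanolysis then removes the trityl ether and the tertiary trimethylsilyl ether but not the aryl silyl ether or the pivalate.

Step 11
Reactants: 16 (1S,2R,3S)-1-[3-methoxy-4-(pivaloyloxy)phenyl]-3-[4-methoxy-3-(triisopropylsilyloxy)benzyl]-2-[(phenylselanyl)methyl]butane-1,2,4-triol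
Product: 18 (2S,3R,4S)-2-[3-methoxy-4-(pivaloyloxy)phenyl]-4-[4-methoxy-3-(triisopropylsilyloxy)benzyl]-3-[(phenylselanyl)methyl]tetrahydrofuran-3-ol, via primary tosylate 17 (not isolated)
Conditions: TsCl (1.1 equiv), Et3N, 4-(dimethylamino)pyridine (cat.), CH2Cl2, 0 °C; evaporate; then KOt-Bu, THF, 0 °C
Reagents that add atoms: none
Why: Selective sulfonylation of the primary C5 hydroxyl, then intramolecular Williamson etherification in which the O1 alkoxide displaces the tosylate in a fast 5-exo-tet closure that should outrun 4-exo attack by O7 or participation by selenium; no bond at C2, C3 or C4 is broken.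

Step 12
Reactants: 18 (2S,3R,4S)-2-[3-methoxy-4-(pivaloyloxy)phenyl]-4-[4-methoxy-3-(triisopropylsilyloxy)benzyl]-3-[(phenylselanyl)methyl]tetrahydrofuran-3-ol
Product: 20 (3S,4S,7S)-4-[3-methoxy-4-(pivaloyloxy)phenyl]-7-[4-methoxy-3-(triisopropylsilyloxy)benzyl]-1,5-dioxaspiro[2.4]heptane, via selenonium salt 19 (not isolated)
Conditions: Me3OBF4, CH2Cl2, 0 °C → rt; evaporate; then KOt-Bu, THF, 0 °C
Reagents that add atoms: none
Why: Alkylation at the soft selenium centre gives a selenonium leaving group that the tertiary O7 alkoxide displaces at C6 in a 3-exo-tet closure (epoxide synthesis from a β-hydroxy selenide), so the C3 configuration set in the photocycloaddition is carried over unchanged.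

Step 13
Reactants: 20 (3S,4S,7S)-4-[3-methoxy-4-(pivaloyloxy)phenyl]-7-[4-methoxy-3-(triisopropylsilyloxy)benzyl]-1,5-dioxaspiro[2.4]heptane
Product: 22 (3S,4S,7S)-7-(3-hydroxy-4-methoxybenzyl)-4-(4-hydroxy-3-methoxyphenyl)-1,5-dioxaspiro[2.4]heptane (CNP0184956.1), via monopivalate 21 (not isolated)
Conditions: Bu4NF, THF, 0 °C; then K2CO3 (0.5 equiv), MeOH, rt; aq. NH4Cl
Reagents that add atoms: none
Why: Fluoride-mediated desilylation of the aryl silyl ether and carbonate-catalysed transesterification of the aryl pivalate with methanol are both too mild to open the 2,2-disubstituted epoxide or to ionise the benzylic C2–O1 bond.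

**Compound list**

1 | 3-(3-hydroxy-4-methoxyphenyl)propanoic acid | COc1ccc(CCC(O)=O)cc1O | starting material
2 | triisopropylsilyl 3-[4-methoxy-3-(triisopropylsilyloxy)phenyl]propanoate | COc1ccc(CCC(=O)O[Si](C(C)C)(C(C)C)C(C)C)cc1O[Si](C(C)C)(C(C)C)C(C)C | intermediate
3 | 3-[4-methoxy-3-(triisopropylsilyloxy)phenyl]propanoic acid | COc1ccc(CCC(O)=O)cc1O[Si](C(C)C)(C(C)C)C(C)C | intermediate
4 | (R)-4-benzyl-2-oxazolidinone | O=C1N[C@H](Cc2ccccc2)CO1 | starting material
5 | mixed anhydride of 3 with pivalic acid | COc1ccc(CCC(=O)OC(=O)C(C)(C)C)cc1O[Si](C(C)C)(C(C)C)C(C)C | intermediate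
6 | (R)-4-benzyl-3-{3-[4-methoxy-3-(triisopropylsilyloxy)phenyl]propanoyl}oxazolidin-2-one | COc1ccc(CCC(=O)N2[C@H](Cc3ccccc3)COC2=O)cc1O[Si](C(C)C)(C(C)C)C(C)C | intermediate
7 | (R)-4-benzyl-3-{(S)-3-hydroxy-2-[4-methoxy-3-(triisopropylsilyloxy)benzyl]propanoyl}oxazolidin-2-one | COc1ccc(C[C@@H](CO)C(=O)N2[C@H](Cc3ccccc3)COC2=O)cc1O[Si](C(C)C)(C(C)C)C(C)C | intermediate
8 | (S)-3-hydroxy-N-methoxy-2-[4-methoxy-3-(triisopropylsilyloxy)benzyl]-N-methylpropanamide | COc1ccc(C[C@@H](CO)C(=O)N(C)OC)cc1O[Si](C(C)C)(C(C)C)C(C)C | intermediate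
9 | (S)-N-methoxy-2-[4-methoxy-3-(triisopropylsilyloxy)benzyl]-N-methyl-3-(trityloxy)propanamide | COc1ccc(C[C@@H](COC(c2ccccc2)(c2ccccc2)c2ccccc2)C(=O)N(C)OC)cc1O[Si](C(C)C)(C(C)C)C(C)C | intermediate
10 | (S)-3-[4-methoxy-3-(triisopropylsilyloxy)benzyl]-4-(trityloxy)butan-2-one | COc1ccc(C[C@@H](COC(c2ccccc2)(c2ccccc2)c2ccccc2)C(C)=O)cc1O[Si](C(C)C)(C(C)C)C(C)C | intermediate
11 | (S)-3-[4-methoxy-3-(triisopropylsilyloxy)benzyl]-2-(trimethylsilyloxy)-4-(trityloxy)but-1-ene | COc1ccc(C[C@@H](COC(c2ccccc2)(c2ccccc2)c2ccccc2)C(=C)O[Si](C)(C)C)cc1O[Si](C(C)C)(C(C)C)C(C)C | intermediate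
12 | vanillin | COc1cc(C=O)ccc1O | starting material
13 | 4-formyl-2-methoxyphenyl pivalate | COc1cc(C=O)ccc1OC(=O)C(C)(C)C | intermediate
14 | (2S,3S)-2-[3-methoxy-4-(pivaloyloxy)phenyl]-3-{(S)-1-[4-methoxy-3-(triisopropylsilyloxy)phenyl]-3-(trityloxy)propan-2-yl}-3-(trimethylsilyloxy)oxetane | COc1ccc(C[C@@H](COC(c2ccccc2)(c2ccccc2)c2ccccc2)[C@]3(O[Si](C)(C)C)CO[C@H]3c4ccc(OC(=O)C(C)(C)C)c(OC)c4)cc1O[Si](C(C)C)(C(C)C)C(C)C | intermediate
15 | (1S,2R,3S)-1-[3-methoxy-4-(pivaloyloxy)phenyl]-3-[4-methoxy-3-(triisopropylsilyloxy)benzyl]-2-[(phenylselanyl)methyl]-2-(trimethylsilyloxy)-4-(trityloxy)butan-1-ol | COc1ccc(C[C@@H](COC(c2ccccc2)(c2ccccc2)c2ccccc2)[C@](O[Si](C)(C)C)(C[Se]c2ccccc2)[C@@H](O)c2ccc(OC(=O)C(C)(C)C)c(OC)c2)cc1O[Si](C(C)C)(C(C)C)C(C)C | intermediate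
16 | (1S,2R,3S)-1-[3-methoxy-4-(pivaloyloxy)phenyl]-3-[4-methoxy-3-(triisopropylsilyloxy)benzyl]-2-[(phenylselanyl)methyl]butane-1,2,4-triol | COc1ccc(C[C@@H](CO)[C@](O)(C[Se]c2ccccc2)[C@@H](O)c2ccc(OC(=O)C(C)(C)C)c(OC)c2)cc1O[Si](C(C)C)(C(C)C)C(C)C | intermediate
17 | 4-O-tosylate of triol 16 (tosyloxy group on C5) | COc1ccc(C[C@@H](COS(=O)(=O)c2ccc(C)cc2)[C@](O)(C[Se]c2ccccc2)[C@@H](O)c2ccc(OC(=O)C(C)(C)C)c(OC)c2)cc1O[Si](C(C)C)(C(C)C)C(C)C | intermediate
18 | (2S,3R,4S)-2-[3-methoxy-4-(pivaloyloxy)phenyl]-4-[4-methoxy-3-(triisopropylsilyloxy)benzyl]-3-[(phenylselanyl)methyl]tetrahydrofuran-3-ol | COc1ccc(C[C@H]2CO[C@@H](c3ccc(OC(=O)C(C)(C)C)c(OC)c3)[C@@]2(O)C[Se]c4ccccc4)cc1O[Si](C(C)C)(C(C)C)C(C)C | intermediate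
19 | methyl(phenyl)selenonium tetrafluoroborate of 18 (mixture at selenium) | COc1ccc(C[C@H]2CO[C@@H](c3ccc(OC(=O)C(C)(C)C)c(OC)c3)[C@@]2(O)C[Se+](C)c4ccccc4)cc1O[Si](C(C)C)(C(C)C)C(C)C.F[B-](F)(F)F | intermediate
20 | (3S,4S,7S)-4-[3-methoxy-4-(pivaloyloxy)phenyl]-7-[4-methoxy-3-(triisopropylsilyloxy)benzyl]-1,5-dioxaspiro[2.4]heptane | COc1ccc(C[C@H]2CO[C@@H](c3ccc(OC(=O)C(C)(C)C)c(OC)c3)[C@@]23CO3)cc1O[Si](C(C)C)(C(C)C)C(C)C | intermediate
21 | (3S,4S,7S)-7-(3-hydroxy-4-methoxybenzyl)-4-[3-methoxy-4-(pivaloyloxy)phenyl]-1,5-dioxaspiro[2.4]heptane | COc1ccc(C[C@H]2CO[C@@H](c3ccc(OC(=O)C(C)(C)C)c(OC)c3)[C@@]23CO3)cc1O | intermediate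
22 | (3S,4S,7S)-7-(3-hydroxy-4-methoxybenzyl)-4-(4-hydroxy-3-methoxyphenyl)-1,5-dioxaspiro[2.4]heptane | COc1ccc(C[C@H]2CO[C@@H](c3ccc(O)c(OC)c3)[C@@]23CO3)cc1O | target

**Step count and risks**

Total step count: 13. Longest linear sequence: 12 steps (steps 1–7 and 9–13, from acid 1).

Steps most likely to fail:

1. Step 9. The photocycloaddition may add to the wrong face of the enol ether relative to C4, since the two C4 arms differ only in remote bulk, or the enol ether may be lost to hydrolysis and hydrogen abstraction before the triplet aldehyde intercepts it. Fallback: the C2–C3 bond is made in the ground state. Setting out from ketone 10, kinetic enolisation and trapping with PhNTf2 should give the terminal enol triflate F1. Nozaki–Hiyama–Kishi coupling with aldehyde 13 (CrCl2, NiCl2 cat., DMF) should give the allylic alcohol F2, whose C2 configuration would have to be secured by chromatographic separation. Camphorsulfonic acid in methanol removes the trityl group to give the diol F3. Primary tosylation gives the tosylate F4, and KOt-Bu closes the 2,4-cis 3-methylenetetrahydrofuran F5. Epoxidation with dimethyldioxirane from the face opposite the cis aryl and benzyl groups should place O7 trans to both, and the route is rejoined at 20.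

2. Step 10. SN2 attack at C6 is slowed because C6 sits next to the fully substituted C3, so the opening may stall or need temperatures at which selenolate begins to demethylate the aryl ethers. Fallback: electrophilic instead of anionic opening. Setting out from oxetane 14, excess Me3SiBr (CH2Cl2, −78 → 0 °C) silylates the ring oxygen, bromide opens the ring at C6 and the trityl ether is exchanged for a silyl ether, giving the tris(trimethylsilyl) ether bromide F6. Methanol with a trace of camphorsulfonic acid gives the bromo triol F7. Primary tosylation gives the tosylate F8, and excess KOt-Bu then closes the tetrahydrofuran (O1 on C5) and the epoxide (O7 on C6) in one operation, returning to the route at 20. The site of bromide attack (C6 rather than the benzylic C2) would have to be confirmed.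

3. Step 12. Methylation may be slow at the hindered phenyl selenide or spill over to oxygen, and the selenonium salt may be deprotonated to an ylide instead of being displaced. Fallback: oxidative instead of alkylative activation. Setting out from 18, excess 3-chloroperoxybenzoic acid with K2HPO4 in methanol should oxidise selenium to the selenone F9 (no syn-elimination is possible because C3 carries no hydrogen). O7 then displaces the selenone under the same mildly basic conditions, returning to the route at 20.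

**Further compounds**

F1 | step 9 | (S)-3-[4-methoxy-3-(triisopropylsilyloxy)benzyl]-4-(trityloxy)but-1-en-2-yl trifluoromethanesulfonate | COc1ccc(C[C@@H](COC(c2ccccc2)(c2ccccc2)c2ccccc2)C(=C)OS(=O)(=O)C(F)(F)F)cc1O[Si](C(C)C)(C(C)C)C(C)C
F2 | step 9 | allylic alcohol ring B–C2H(OH)–C3(=C6H2)–C4H(C5H2OTr)(C8H2–ring A), C2 and C4 as in 16 | COc1ccc(C[C@@H](COC(c2ccccc2)(c2ccccc2)c2ccccc2)C(=C)[C@@H](O)c2ccc(OC(=O)C(C)(C)C)c(OC)c2)cc1O[Si](C(C)C)(C(C)C)C(C)C
F3 | step 9 | detritylated diol of F2 (C2–OH and C5–OH) | COc1ccc(C[C@@H](CO)C(=C)[C@@H](O)c2ccc(OC(=O)C(C)(C)C)c(OC)c2)cc1O[Si](C(C)C)(C(C)C)C(C)C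
F4 | step 9 | C5 tosylate of diol F3 | COc1ccc(C[C@@H](COS(=O)(=O)c2ccc(C)cc2)C(=C)[C@@H](O)c2ccc(OC(=O)C(C)(C)C)c(OC)c2)cc1O[Si](C(C)C)(C(C)C)C(C)C
F5 | step 9 | 2,4-cis 2-[3-methoxy-4-(pivaloyloxy)phenyl]-4-[4-methoxy-3-(triisopropylsilyloxy)benzyl]-3-methylenetetrahydrofuran | COc1ccc(C[C@H]2CO[C@@H](c3ccc(OC(=O)C(C)(C)C)c(OC)c3)C2=C)cc1O[Si](C(C)C)(C(C)C)C(C)C
F6 | step 10 | tris(trimethylsilyl) ether of the C6 bromide (O1, O7 and C5–O silylated) | COc1ccc(C[C@@H](CO[Si](C)(C)C)[C@](O[Si](C)(C)C)(CBr)[C@@H](O[Si](C)(C)C)c2ccc(OC(=O)C(C)(C)C)c(OC)c2)cc1O[Si](C(C)C)(C(C)C)C(C)C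
F7 | step 10 | bromo triol (C6–Br analogue of 16) | COc1ccc(C[C@@H](CO)[C@](O)(CBr)[C@@H](O)c2ccc(OC(=O)C(C)(C)C)c(OC)c2)cc1O[Si](C(C)C)(C(C)C)C(C)C
F8 | step 10 | C5 tosylate of bromo triol F7 | COc1ccc(C[C@@H](COS(=O)(=O)c2ccc(C)cc2)[C@](O)(CBr)[C@@H](O)c2ccc(OC(=O)C(C)(C)C)c(OC)c2)cc1O[Si](C(C)C)(C(C)C)C(C)C
F9 | step 12 | phenyl selenone of 18 | COc1ccc(C[C@H]2CO[C@@H](c3ccc(OC(=O)C(C)(C)C)c(OC)c3)[C@@]2(O)C[Se](=O)(=O)c4ccccc4)cc1O[Si](C(C)C)(C(C)C)C(C)C
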